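Temperature changes once in dawn, at 25 min, so that moment is what to watch.

| flask | substrate | partner | temperature | remark | time |
|---|---|---|---|---|---|
| east | 0.42 M | 1 equiv | 48 °C | run made earlier |  |
| north | 1.3 M | 1 equiv | 64 °C | run made earlier |  |
| noon | 0.60 M | 1.00 equiv |  | at 70 °C throughout | 2.0 h |
| dawn | 2.0 M | 1.00 equiv |  | at 70 °C until 25 min, from then on at 40 °C | 2.0 h |

- east (time / h: target / %, isomer of the product / %): 0.667: 0, 3; 1.33: 3, 2; 2.00: 7, 2; 3.00: 5, 0; 4.00: 6, 4
- north (time / min: target / %, isomer of the product / %): 6.00: 0, 5; 15.0: 10, 3; 30.0: 9, 8; 50.0: 15, 20; 60.0: 15, 23; 80.0: 10, 27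

(each reading ± 2 percentage points)

- where the amount of substrate changes, what is given in equivalents or mol% on it follows

1. the flask that ends with the higher share of target in all that became target or isomer of the product or side product, or "neither" when 2 percentage points or less lies between them (noon / dawn / neither)
2. share of target in all that became target or isomer of the product or side product, noon
3. share of target in all that became target or isomer of the product or side product, dawn

In the north run the target reads 15% at 60.0 min and 10% at 80.0 min, while the isomer climbs to 27%. So the share of target in target plus isomer falls with time: 42.9% at 50.0 min, 39.5% at 60.0 min, 27.0% at 80.0 min. These are readings with their scatter, and I use them as a ruler, counting side product as zero.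

I need each flask's place on that ruler. My first link treats the last readings of both runs as second-order conversion, which gives the formation ratio in the table. Taking the logarithm of a rate as linear in temperature, I scale that ratio to the cooling and to the step from north's temperature up to 70 °C.

The weak link is that formation is the wrong clock for a share. So I reforge it from the share itself: east shows 60.0% at 4.00 h, north 52.9% at 30.0 min, and I take these as one point within the scatter.

| clock | north over east | cooling factor | hot over north | dawn on north's clock |
|---|---|---|---|---|
| formation | 5.12 | 21.4 | 1.85 | 54.3 min |
| share | 8.00 | 49.4 | 2.18 | 58.7 min |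

The last cell is the north-equivalent time: the minutes at north's temperature that move the share as far as the flask's own programme does. The steeper clock shrinks the cold stage but stretches the hot minutes, so both rows land near the reading at 60.0 min, and I commit to about 39.5% for dawn. Noon reaches 262 min on the same clock, past the last reading, so I put noon below 27.0%. The ruler comes from [substrate] = 1.3 M, against 2.0 M in dawn and 0.60 M in noon, and I leave that unchecked.

The forecast says dawn, with noon at 7% and dawn at 45%, above my figure: “Cooling nearly stops isomerisation while some target still forms”.

The simulation gives noon 11.9% and dawn 39.2%, so dawn ends higher, and the forecast's dawn stands 5.8 percentage points above the result.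

    substrate + partner → intermediate + released group (k = 7.79 × 10⁻⁴ L mol⁻¹ s⁻¹, Ea = 92.0 kJ mol⁻¹)
    intermediate ⇌ target (K = 0.826, k = 0.00266 s⁻¹, Ea = 107 kJ mol⁻¹, ΔH = −7.00 kJ mol⁻¹)
    intermediate ⇌ isomer of the product (K = 14.6, k = 8.49 × 10⁻⁴ s⁻¹, Ea = 111 kJ mol⁻¹, ΔH = −34.0 kJ mol⁻¹)
    target + released group → side product (k = 9.89 × 10⁻⁵ L mol⁻¹ s⁻¹, Ea = 91.0 kJ mol⁻¹)
    substrate ⇌ dormant form (K = 0.760, k = 0.00280 s⁻¹, Ea = 102 kJ mol⁻¹, ΔH = −39.0 kJ mol⁻¹)
    (constants at 70 °C)

Noon's share stays low mainly because target runs back to intermediate: with that backward run struck out, noon ends at 70.3%, not 11.9%. Part of dawn's share comes from the temperature programme: without it, dawn ends at 7.43%, not 39.2%. Target is the kinetic product here, in the sense of kinetic against thermodynamic control, and 58.7 min is my measure of how far dawn has slipped. In the same dawn flask left until 8.0 h, the north-equivalent time grows to 74.6 min, where the north readings give 30.4%. That flask stands at 31.6%.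

The data stem from a simulated flask for an exercise, and the scatter is random.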